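**Plan**

- Ring numbering used throughout: O1–O2–C3(OMe, enyne chain)–C4–C5–C6(H, arm C7–C8 = CH2CO2H). C3 is a methoxy peroxyketal carbon in a 1,4 relation to the peroxy-bearing C6, so the 1,2-dioxane is the methanol-capped ring form of a γ-hydroperoxy ketone and can be closed by peroxyketalization.
- Retrosynthetic cuts, in order: C8 acid back to a primary silyl ether; O2–C3 (ring opened to a hydroperoxy dimethyl ketal); O1–C6 (hydroperoxide from a mesylate and H2O2); C4–C5 (ketone hydrazone azaenolate plus terminal epoxide); the ketone methyl (MeLi on an acid); alkyne–alkene C–C (Sonogashira).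
- Forward: the enyne chain is built first (vinyl iodide + hex-5-ynoic acid, then methyl ketone and hydrazone) and joined to the four-carbon epoxide. C6 mesylate, C3 ketal and C6 hydroperoxide follow; the only ring is then closed, and desilylation and oxidation of C8 finish the route.
- Stereochemistry: C6 derives from the (S)-triol acetonide 9; it is kept through epoxide 13 and its opening and inverted once in the peroxide SN2 (R to S). C3 is set by thermodynamic (anomeric) control in the ring closure. The E-alkene comes from syn-hydrozirconation.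

Key step: step 12

Assumption: acetonide 9 is bought as such (it is the commercial 1,2-acetonide of (S)-butane-1,2,4-triol); if only the triol is at hand, acetone/TsOH should give 9 in one extra step.

**Route**

Step 1
Reactants: 1 undec-1-yne
Product: 3 (E)-1-iodoundec-1-ene, via alkenylzirconocene chloride 2 (not isolated)
Conditions: Cp2Zr(H)Cl, THF, rt; then I2, 0 °C
Reagents that add atoms: iodine, II
Why: Hydrozirconation of a terminal alkyne with the Schwartz reagent is a syn, anti-Markovnikov addition that puts zirconium on the terminal carbon, and iodinolysis of the C–Zr bond goes with retention, so the E-iodide should result.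

Step 2
Reactants: 3 (E)-1-iodoundec-1-ene; 4 hex-5-ynoic acid
Product: 5 (E)-heptadec-7-en-5-ynoic acid
Conditions: PdCl2(PPh3)2 (cat.), CuI (cat.), Et3N, THF, rt; dilute HCl work-up
Reagents that add atoms: none
Why: Sonogashira coupling of an alkenyl iodide with a terminal alkyne (zerovalent palladium with CuI as co-catalyst) keeps the alkene geometry, and the acid is carried as its triethylammonium carboxylate.

Step 3
Reactants: 5 (E)-heptadec-7-en-5-ynoic acid
Product: 7 (E)-octadec-8-en-6-yn-2-one, via dilithium gem-diolate 6 (not isolated)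
Conditions: MeLi (2.2 equiv), Et2O, 0 °C to rt; inverse quench into cold 1 M HCl
Reagents that add atoms: methyllithium, [Li]C
Why: Addition of methyllithium to a lithium carboxylate stops at the dilithium gem-diolate, which collapses to the methyl ketone only on acidic quench (the classical acid-to-methyl-ketone conversion); the internal enyne has no acidic proton.

Step 4
Reactants: 7 (E)-octadec-8-en-6-yn-2-one
Product: 8 (E)-octadec-8-en-6-yn-2-one N,N-dimethylhydrazone
Conditions: Me2NNH2 (excess), AcOH (cat.), EtOH, 60 °C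
Reagents that add atoms: N,N-dimethylhydrazine, CN(C)N
Why: Condensation of a ketone with N,N-dimethylhydrazine gives the hydrazone needed for regioselective α-metalation; the C=N isomer mixture is of no consequence.

Step 5
Reactants: 9 2-[(4S)-2,2-dimethyl-1,3-dioxolan-4-yl]ethanol
Product: 10 tert-butyl{2-[(4S)-2,2-dimethyl-1,3-dioxolan-4-yl]ethoxy}diphenylsilane
Conditions: TBDPSCl, imidazole, CH2Cl2, 0 °C to rt
Reagents that add atoms: tert-butyl(chloro)diphenylsilane, CC(C)(C)[Si](Cl)(c1ccccc1)c1ccccc1
Why: Standard silylation of a primary alcohol; the TBDPS ether is chosen because it has to survive acidic methanol in steps 10 and 12 and cold aqueous base in step 11.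

Step 6
Reactants: 10 tert-butyl{2-[(4S)-2,2-dimethyl-1,3-dioxolan-4-yl]ethoxy}diphenylsilane
Product: 11 (2S)-4-[(tert-butyldiphenylsilyl)oxy]butane-1,2-diol
Conditions: 80% aq. AcOH, rt to 40 °C
Reagents that add atoms: none
Why: Acid hydrolysis of the isopropylidene ketal; a primary TBDPS ether is stable to aqueous acetic acid and the stereocenter is not touched.

Step 7
Reactants: 11 (2S)-4-[(tert-butyldiphenylsilyl)oxy]butane-1,2-diol
Product: 13 tert-butyl{2-[(2S)-oxiran-2-yl]ethoxy}diphenylsilane, via primary monotosylate 12 (not isolated)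
Conditions: TsCl (1.05 equiv), Et3N, Bu2SnO (cat.), CH2Cl2, 0 °C to rt; then K2CO3, MeOH, rt
Reagents that add atoms: none
Why: Tin-catalysed sulfonylation selects the primary hydroxyl of the 1,2-diol, and the secondary alkoxide then closes the oxirane by 3-exo-tet displacement at C1, so the stereocenter keeps its (S) configuration.

Step 8
Reactants: 8 (E)-octadec-8-en-6-yn-2-one N,N-dimethylhydrazone; 13 tert-butyl{2-[(2S)-oxiran-2-yl]ethoxy}diphenylsilane
Product: 16 (3R,12E)-1-[(tert-butyldiphenylsilyl)oxy]-3-hydroxydocos-12-en-10-yn-6-one, via lithium azaenolate 14 (not isolated), via hydroxy hydrazone 15 (not isolated)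
Conditions: LDA (1.1 equiv), THF, −78 to 0 °C; 13, −78 °C to rt; H2O quench; then sat. aq. oxalic acid/Et2O, rt
Reagents that add atoms: water, O (carbonyl oxygen of 16, from hydrazone hydrolysis)
Why: Dimethylhydrazone azaenolate alkylation: LDA deprotonates the hydrazone kinetically at the methyl group, the azaenolate opens the terminal epoxide at its CH2 by SN2 (C4–C5 bond; the carbinol center is untouched and becomes R only through the change in priorities), and mild biphasic hydrolysis releases the γ-hydroxy ketone.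

Step 9
Reactants: 16 (3R,12E)-1-[(tert-butyldiphenylsilyl)oxy]-3-hydroxydocos-12-en-10-yn-6-one
Product: 17 (3R,12E)-1-[(tert-butyldiphenylsilyl)oxy]-6-oxodocos-12-en-10-yn-3-yl methanesulfonate
Conditions: MsCl, Et3N, CH2Cl2, −10 °C
Reagents that add atoms: methanesulfonyl chloride, CS(=O)(=O)Cl
Why: Sulfonylation of the open-chain secondary alcohol forms only an O–S bond, so the configuration is retained, and it blocks the hydroxyl before the ketone is ketalized.

Step 10
Reactants: 17 (3R,12E)-1-[(tert-butyldiphenylsilyl)oxy]-6-oxodocos-12-en-10-yn-3-yl methanesulfonate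
Product: 18 (3R,12E)-1-[(tert-butyldiphenylsilyl)oxy]-6,6-dimethoxydocos-12-en-10-yn-3-yl methanesulfonate
Conditions: HC(OMe)3, MeOH, CSA (cat.), 0 °C to rt; Et3N quench
Reagents that add atoms: trimethyl orthoformate, COC(OC)OC (net source of the two methoxy groups; methanol, CO, is the exchanging solvent)
Why: Acid-catalysed ketalization driven by the orthoester as water scavenger; the secondary mesylate and the TBDPS ether should tolerate brief catalytic acid in methanol at or below room temperature.

Step 11
Reactants: 18 (3R,12E)-1-[(tert-butyldiphenylsilyl)oxy]-6,6-dimethoxydocos-12-en-10-yn-3-yl methanesulfonate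
Product: 19 tert-butyl{[(3S,12E)-3-hydroperoxy-6,6-dimethoxydocos-12-en-10-yn-1-yl]oxy}diphenylsilane
Conditions: 50% aq. H2O2 (large excess), KOH, MeOH/THF, 0 °C to rt
Reagents that add atoms: hydrogen peroxide, OO
Why: SN2 displacement of a secondary methanesulfonate by the hydroperoxide anion (an alpha-effect nucleophile; the classical sulfonate route to alkyl hydroperoxides) goes with inversion, turning the (R)-mesylate into the (S)-hydroperoxide, while the ketal, silyl ether and enyne are inert to cold alkaline H2O2.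

Step 12
Reactants: 19 tert-butyl{[(3S,12E)-3-hydroperoxy-6,6-dimethoxydocos-12-en-10-yn-1-yl]oxy}diphenylsilane
Product: 20 tert-butyl{2-[(3R,6S)-3-[(E)-hexadec-6-en-4-yn-1-yl]-3-methoxy-1,2-dioxan-6-yl]ethoxy}diphenylsilane
Conditions: PPTS (0.2 equiv), MeOH (dilute), rt; NaHCO3 quench
Reagents that add atoms: none
Why: PPTS protonates one methoxy group of the C3 ketal, methanol leaves, and the C3 methoxy oxocarbenium ion is captured by the terminal oxygen of the C6 hydroperoxide, forming the O2–C3 bond. The closest known reaction type is the acid-catalysed conversion of γ-hydroperoxy ketones or their ketals into 3-alkoxy-1,2-dioxanes in an alcohol. The 1,2-dioxane closes in the 6-exo-trig mode, the C=O+ bond of the oxocarbenium ion staying outside the new ring. C6 is not touched (6S from step 11), and the new stereocenter C3 is set under thermodynamic control because ring opening and methoxy exchange are reversible in acidic methanol: the favoured chair carries the C3 methoxy group axial (anomeric stabilisation by O2) with the enyne chain and the C6 arm both equatorial, which is the 3R,6S isomer with methoxy cis to the arm. The selectivity needed is the cyclic peroxyketal over the open-chain ketal and over intermolecular peroxyketals; it is secured by the 1,4 spacing of C3 and C6 (six-membered ring), by dilution and by the greater stability of peroxyketals relative to dialkyl ketals. PPTS in methanol at room temperature should leave the primary TBDPS ether and the enyne intact.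

Step 13
Reactants: 20 tert-butyl{2-[(3R,6S)-3-[(E)-hexadec-6-en-4-yn-1-yl]-3-methoxy-1,2-dioxan-6-yl]ethoxy}diphenylsilane
Product: 21 2-[(3R,6S)-3-[(E)-hexadec-6-en-4-yn-1-yl]-3-methoxy-1,2-dioxan-6-yl]ethanol
Conditions: HF·pyridine, pyridine, THF, 0 °C to rt
Reagents that add atoms: none
Why: Fluoride-driven desilylation (Si–F bond formation) in buffered, weakly acidic HF·pyridine avoids the basic conditions that could trigger Kornblum–DeLaMare cleavage of the peroxide at C6–H.

Step 14
Reactants: 21 2-[(3R,6S)-3-[(E)-hexadec-6-en-4-yn-1-yl]-3-methoxy-1,2-dioxan-6-yl]ethanol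
Product: 23 2-[(3R,6S)-3-[(E)-hexadec-6-en-4-yn-1-yl]-3-methoxy-1,2-dioxan-6-yl]acetic acid, via β-peroxy aldehyde 22 (not isolated)
Conditions: TEMPO (0.2 equiv), PhI(OAc)2 (2.5 equiv), MeCN/H2O (1:1), 0 °C to rt
Reagents that add atoms: water, O (second oxygen of the carboxyl group)
Why: Nitroxyl-catalysed oxidation takes the primary alcohol through the aldehyde and its hydrate to the carboxylic acid in one flask without a basic step, so the β-peroxy aldehyde is never isolated, and the peroxide, peroxyketal and enyne are inert to the oxoammonium oxidant.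

**Compound list**

1 | undec-1-yne | CCCCCCCCCC#C | starting material
2 | chlorobis(cyclopentadienyl)[(E)-undec-1-en-1-yl]zirconium | CCCCCCCCC/C=C/[Zr](Cl)(C1C=CC=C1)C1C=CC=C1 | intermediate (not isolated)
3 | (E)-1-iodoundec-1-ene | CCCCCCCCC/C=C/I | intermediate
4 | hex-5-ynoic acid | C#CCCCC(=O)O | starting material
5 | (E)-heptadec-7-en-5-ynoic acid | CCCCCCCCC/C=C/C#CCCCC(=O)O | intermediate
6 | dilithium (E)-octadec-8-en-6-yne-2,2-diolate | CCCCCCCCC/C=C/C#CCCCC(C)(O[Li])O[Li] | intermediate (not isolated)
7 | (E)-octadec-8-en-6-yn-2-one | CCCCCCCCC/C=C/C#CCCCC(C)=O | intermediate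
8 | (E)-octadec-8-en-6-yn-2-one N,N-dimethylhydrazone (C=N isomer mixture) | CCCCCCCCC/C=C/C#CCCCC(C)=NN(C)C | intermediate
9 | 2-[(4S)-2,2-dimethyl-1,3-dioxolan-4-yl]ethanol | CC1(C)OC[C@H](CCO)O1 | starting material
10 | tert-butyl{2-[(4S)-2,2-dimethyl-1,3-dioxolan-4-yl]ethoxy}diphenylsilane | CC1(C)OC[C@H](CCO[Si](c2ccccc2)(c2ccccc2)C(C)(C)C)O1 | intermediate
11 | (2S)-4-[(tert-butyldiphenylsilyl)oxy]butane-1,2-diol | OC[C@@H](O)CCO[Si](c1ccccc1)(c1ccccc1)C(C)(C)C | intermediate
12 | (2S)-4-[(tert-butyldiphenylsilyl)oxy]-2-hydroxybutyl 4-methylbenzenesulfonate | Cc1ccc(cc1)S(=O)(=O)OC[C@@H](O)CCO[Si](c2ccccc2)(c3ccccc3)C(C)(C)C | intermediate (not isolated)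
13 | tert-butyl{2-[(2S)-oxiran-2-yl]ethoxy}diphenylsilane | C1O[C@H]1CCO[Si](c2ccccc2)(c3ccccc3)C(C)(C)C | intermediate
14 | lithium azaenolate of hydrazone 8 (metalated at the former methyl carbon) | CCCCCCCCC/C=C/C#CCCCC(=C)N([Li])N(C)C | intermediate (not isolated)
15 | (3R,12E)-1-[(tert-butyldiphenylsilyl)oxy]-6-(2,2-dimethylhydrazinylidene)docos-12-en-10-yn-3-ol | CCCCCCCCC/C=C/C#CCCCC(CC[C@@H](O)CCO[Si](c1ccccc1)(c1ccccc1)C(C)(C)C)=NN(C)C | intermediate (not isolated)
16 | (3R,12E)-1-[(tert-butyldiphenylsilyl)oxy]-3-hydroxydocos-12-en-10-yn-6-one | CCCCCCCCC/C=C/C#CCCCC(=O)CC[C@@H](O)CCO[Si](c1ccccc1)(c1ccccc1)C(C)(C)C | intermediate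
17 | (3R,12E)-1-[(tert-butyldiphenylsilyl)oxy]-6-oxodocos-12-en-10-yn-3-yl methanesulfonate | CCCCCCCCC/C=C/C#CCCCC(=O)CC[C@@H](OS(C)(=O)=O)CCO[Si](c1ccccc1)(c1ccccc1)C(C)(C)C | intermediate
18 | (3R,12E)-1-[(tert-butyldiphenylsilyl)oxy]-6,6-dimethoxydocos-12-en-10-yn-3-yl methanesulfonate | CCCCCCCCC/C=C/C#CCCCC(OC)(OC)CC[C@@H](OS(C)(=O)=O)CCO[Si](c1ccccc1)(c1ccccc1)C(C)(C)C | intermediate
19 | tert-butyl{[(3S,12E)-3-hydroperoxy-6,6-dimethoxydocos-12-en-10-yn-1-yl]oxy}diphenylsilane | CCCCCCCCC/C=C/C#CCCCC(OC)(OC)CC[C@H](OO)CCO[Si](c1ccccc1)(c1ccccc1)C(C)(C)C | intermediate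
20 | tert-butyl{2-[(3R,6S)-3-[(E)-hexadec-6-en-4-yn-1-yl]-3-methoxy-1,2-dioxan-6-yl]ethoxy}diphenylsilane | CCCCCCCCC/C=C/C#CCCC[C@]1(OC)CC[C@@H](CCO[Si](c2ccccc2)(c2ccccc2)C(C)(C)C)OO1 | intermediate
21 | 2-[(3R,6S)-3-[(E)-hexadec-6-en-4-yn-1-yl]-3-methoxy-1,2-dioxan-6-yl]ethanol | CCCCCCCCC/C=C/C#CCCC[C@]1(OC)CC[C@@H](CCO)OO1 | intermediate
22 | 2-[(3R,6S)-3-[(E)-hexadec-6-en-4-yn-1-yl]-3-methoxy-1,2-dioxan-6-yl]acetaldehyde | CCCCCCCCC/C=C/C#CCCC[C@]1(OC)CC[C@@H](CC=O)OO1 | intermediate (not isolated)
23 | 2-[(3R,6S)-3-[(E)-hexadec-6-en-4-yn-1-yl]-3-methoxy-1,2-dioxan-6-yl]acetic acid | CCCCCCCCC/C=C/C#CCCC[C@]1(OC)CC[C@@H](CC(=O)O)OO1 | target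

**Step count and risks**

Total step count: 14. Longest linear sequence: 11 steps (steps 1–4 and 8–14, from undec-1-yne); the epoxide branch (steps 5–7) joins at step 8.

Steps most likely to fail:

1. Step 11. Elimination to alkenes may compete with substitution. A ketal methoxy oxygen may expel the mesylate through a five-membered oxonium ion. The new hydroperoxide may be alkylated a second time, or hydroxide may slowly remove the silyl group. Fallback: from 18, displacement with a mono-protected hydrogen peroxide, 2-methoxyprop-2-yl hydroperoxide (CsOH·H2O, DMF, 0 °C), a known inverting substitution of secondary sulfonates in a dipolar aprotic medium, should give tert-butyl{[(3S,12E)-6,6-dimethoxy-3-[(2-methoxypropan-2-yl)peroxy]docos-12-en-10-yn-1-yl]oxy}diphenylsilane F1. In PPTS/MeOH, the medium of step 12, the 2-methoxyprop-2-yl group passes to methanol, hydroperoxide 19 forms in the flask and closes, and the route is rejoined at 20.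

2. Step 12. Ring closure may stay incomplete because the solvent holds part of the material as the open-chain ketal. Equilibration at C3 may be slow, leaving the epimer with equatorial methoxy. The free hydroperoxide may also decompose on long exposure to acid. Fallback: close the ring irreversibly at the other peroxide bond. From 18, urea–H2O2 with Sc(OTf)3 (cat.) in MeOH should exchange one ketal methoxy for a hydroperoxy group, giving (3R,12E)-1-[(tert-butyldiphenylsilyl)oxy]-6-hydroperoxy-6-methoxydocos-12-en-10-yn-3-yl methanesulfonate F2 (both configurations at the ketal carbon). KOtBu/18-crown-6 in toluene at 0 °C then closes the 1,2-dioxane by intramolecular SN2 at C6 with inversion (6-exo-tet) to tert-butyl{2-[(6S)-3-[(E)-hexadec-6-en-4-yn-1-yl]-3-methoxy-1,2-dioxan-6-yl]ethoxy}diphenylsilane as the C3-epimer mixture F3. Brief PPTS/MeOH treatment, which now only exchanges the exocyclic methoxy group through the cyclic peroxycarbenium ion, should converge F3 on 20.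

3. Step 10. The carbonyl or ketal oxygen may displace the γ-mesylate (five-membered oxonium ion leading to a 2-methoxytetrahydrofuran and loss of the C6 leaving group), or ketalization may be slow and accompanied by silyl loss. Fallback: install the ketal while C6 carries a group that cannot leave. From 16, acetylation (Ac2O, pyridine, DMAP) should give (3R,12E)-1-[(tert-butyldiphenylsilyl)oxy]-6-oxodocos-12-en-10-yn-3-yl acetate F4. Ketalization as in step 10 gives (3R,12E)-1-[(tert-butyldiphenylsilyl)oxy]-6,6-dimethoxydocos-12-en-10-yn-3-yl acetate F5. K2CO3/MeOH frees the base-stable (3R,12E)-1-[(tert-butyldiphenylsilyl)oxy]-6,6-dimethoxydocos-12-en-10-yn-3-ol F6 (handled on Et3N-deactivated silica), and mesylation (MsCl, Et3N, −10 °C) returns to 18.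

Further compounds
F1 | step 11 | tert-butyl{[(3S,12E)-6,6-dimethoxy-3-[(2-methoxypropan-2-yl)peroxy]docos-12-en-10-yn-1-yl]oxy}diphenylsilane | CCCCCCCCC/C=C/C#CCCCC(OC)(OC)CC[C@H](OOC(C)(C)OC)CCO[Si](c1ccccc1)(c1ccccc1)C(C)(C)C
F2 | step 12 | (3R,12E)-1-[(tert-butyldiphenylsilyl)oxy]-6-hydroperoxy-6-methoxydocos-12-en-10-yn-3-yl methanesulfonate (both configurations at the ketal carbon) | CCCCCCCCC/C=C/C#CCCCC(OC)(OO)CC[C@@H](OS(C)(=O)=O)CCO[Si](c1ccccc1)(c1ccccc1)C(C)(C)C
F3 | step 12 | tert-butyl{2-[(6S)-3-[(E)-hexadec-6-en-4-yn-1-yl]-3-methoxy-1,2-dioxan-6-yl]ethoxy}diphenylsilane (C3-epimer mixture) | CCCCCCCCC/C=C/C#CCCCC1(OC)CC[C@@H](CCO[Si](c2ccccc2)(c2ccccc2)C(C)(C)C)OO1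
F4 | step 10 | (3R,12E)-1-[(tert-butyldiphenylsilyl)oxy]-6-oxodocos-12-en-10-yn-3-yl acetate | CCCCCCCCC/C=C/C#CCCCC(=O)CC[C@@H](OC(C)=O)CCO[Si](c1ccccc1)(c1ccccc1)C(C)(C)C
F5 | step 10 | (3R,12E)-1-[(tert-butyldiphenylsilyl)oxy]-6,6-dimethoxydocos-12-en-10-yn-3-yl acetate | CCCCCCCCC/C=C/C#CCCCC(OC)(OC)CC[C@@H](OC(C)=O)CCO[Si](c1ccccc1)(c1ccccc1)C(C)(C)C
F6 | step 10 | (3R,12E)-1-[(tert-butyldiphenylsilyl)oxy]-6,6-dimethoxydocos-12-en-10-yn-3-ol | CCCCCCCCC/C=C/C#CCCCC(OC)(OC)CC[C@@H](O)CCO[Si](c1ccccc1)(c1ccccc1)C(C)(C)C
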